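## Analysis of the target

Compound 14 is a 1-aryl-1,2-dihydronaphthalene. Ring A is aromatic and carries methoxy groups at C6, C7 and C8. It is fused at C4a/C8a to ring B (C1–C4), whose C3=C4 double bond is conjugated with ring A. C1 bears the 3,4-dimethoxyphenyl group, and C2 and C3 bear the hydroxymethyl carbons C9' and C9. The two stereocentres, C1 (R) and C2 (S), are adjacent and trans; C3 is trigonal.

The sensitive parts are the styrene-type alkene (oxidative aromatisation, migration into C2=C3 or C1=C2 once C2–H is acidic), the allylic alcohol at C9 and the electron-rich rings. The difficulty is C1: a diarylmethine on the most crowded carbon of ring A (C8a, next to the C8 methoxy), with no functional group nearby to direct an asymmetric reaction once ring B exists.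

The route rests on one feature. At the ester oxidation level of C9 and C9', the C3–C4 bond joins an ester α-carbon to a carbon attached to ring A, so it is the bond of a Dieckmann condensation onto a ring A ester. C2 is then α to the C9' ester and can be equilibrated, whereas C1 has no acidifying group and can be set early and carried through.

## Retrosynthetic reasoning

**14 to 13.** No skeletal bond is cut first. Both hydroxymethyl groups go back to methyl esters, giving the unsaturated diester 13. This puts C9 and C9' at the level where C3 can be an enolate carbon and C2 an epimerisable centre. Forward, a hydride reagent that adds 1,2 to a conjugated ester must reduce both esters and leave C3=C4 alone.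

**13 to 10.** The alkene is traced to a C4 carbonyl: 13 comes from the enolised keto diester 10 by reduction to alcohol 11 and elimination through sulfonate 12. Only a C–O bond changes. The gain is that C4 becomes a ketone between ring A and an ester-bearing C3, a β-keto ester. Forward, the oxygen must leave without disturbing C2.

**10 to 9.** The C3–C4 bond is cut. It is the one ring B bond whose formation is reversible and ends in a stabilised enolate, so ring size and C2 configuration can be left to equilibrium. Cutting C1–C8a instead would need an electrophilic closure onto the crowded ring A carbon and would create C1 during ring formation. The open-chain triester 9 has C1 as its only fixed stereocentre. Forward, the closure must use C3 rather than C2, give the six- rather than the five-membered ring, and leave C2 trans to C1.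

**9 to 5.** The C2–C3 bond to the acetate arm is cut, but not by direct enolate alkylation of diester 5. The ester enolate of 5 sits five atoms from the ring A ester, and its closure to a five-membered, deprotonable keto ester would be fast and downhill. That closure is therefore used: 5 closes to the indanone keto ester 7, whose stabilised enolate is alkylated by bromoacetate 6 to give 8. In 8 the carbon between the carbonyls is quaternary, so catalytic alkoxide opens the ring to 9. The cost is one step; the gain is an alkylation under weak base with no competing pathway.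

**5 to 4.** The C1–H bond is cut: 5 comes from the β,β-diaryl acrylate 4 by catalytic asymmetric hydrogenation. C1 must be set before any base-mediated step and by a catalyst, and the two aryl groups on the alkene carbon differ strongly in shape.

**4 to 2 and 3.** The C1–C8a bond is cut: arylation of cinnamate 3 with aryl bromide 2. The mechanism fixes the alkene geometry, which the hydrogenation needs.

**2 to 1.** The C–Br bond is cut; the two free positions of ester 1 are equivalent.

## Alternatives that were turned down

**Alternative 1:** C2–C3 and C1–C8a are opened together, leading to the ester A1 of a cinnamyl alcohol with an arylpropiolic acid. Forward, a cationic gold catalyst with a chiral bisphosphine activates the ynoate. The alkene attacks through C2, closing the lactone, and the benzylic cation at C1 is captured by ring A at C8a. This gives lactone A2 with both rings and both stereocentres; hydride reduction of A2 gives 14.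
- For: about a third of the length of the chosen route, fully convergent, and the E-alkene geometry should translate into the trans relationship.
- Against: the ester tether prefers the conformer that holds alkyne and alkene apart, and the ynoate is a poor ligand for gold. The C1 cation is strongly stabilised by the dimethoxyphenyl group and may rotate or form reversibly, eroding both trans fidelity and enantiomeric purity. Ring A must attack through a carbon flanked by a methoxy group. Both centres depend on one event with no later correction at C1.
- Comparison: Alternative 1 is clearly stronger on step economy. The chosen route offers instead a C1 centre set on an acyclic alkene and measurable at 5 before further investment, and a C2 centre that corrects itself.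

**Alternative 2:** C4 is excised (C3–C4 and C4–C4a), contracting ring B to the trans indanone A3 with C9' as a silyl ether. Forward, a boron Lewis acid promotes addition of the diazo compound A4 to the carbonyl, and 1,2-shift of C4a gives the 2-tetralone A5.
- For: the trans C1/C2 relationship is fixed early on a rigid five-membered ring, at least as securely as in the chosen route.
- Against: migration of C4a competes with migration of the secondary C2, and a second insertion into the more reactive tetralone is possible. A5 is a β-silyloxy ketone with an acidic C2–H, so the base needed to make the C3=C4 enol sulfonate can expel silanolate and erase C2. C9 is absent from A5 and would need enol sulfonate formation, a palladium-catalysed carbonylation and deprotection.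
- Comparison: the length is equal or greater. The chosen route carries C9 and C9' from the start, and its ring-forming step leaves at C4 exactly the oxygen needed for the alkene.

**Alternative 3:** C1–C2 and C3–C4 are cut in a [4+2] sense, giving the 2-benzylbenzaldehyde A6 and the dienophile A7. Forward, irradiation at 365 nm moves a hydrogen from the diarylmethane carbon to the carbonyl oxygen. The resulting hydroxy-o-quinodimethane, held by a titanium Lewis acid with a chiral diol, adds A7 to give the tetralin A8. Dehydration of A8 would give 13 directly.
- For: the shortest access to 13 (two steps from A6), with all carbons at the right oxidation level and the C4 hydroxyl as a built-in leaving group.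
- Against: templating by the Lewis acid needs a donor next to the formyl group, but in A6 that position (C5) is hydrogen and the nearest methoxy is meta, so facial control is poorly supported. The C8 methoxy crowds the dienol terminus that becomes C1. Endo/exo selection decides the C1/C2 relationship. A6 itself needs a diarylmethane synthesis.
- Comparison: Alternative 3 is stronger on step count. It is weaker on C1, the one centre that cannot be corrected later. The chosen route sets C1 alone, thermally, by a catalyst class suited to the substrate.

Key step: step 6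

Remark: the sense of induction of the iridium catalyst on alkene 4 is assumed, not predicted; the ligand enantiomer meant is the one that gives (R)-5, and its antipode is used if the sense is opposite.
Remark: esters 1 and 3 are taken as purchased; each is one acid-catalysed esterification from the parent acid.

## Route

**Step 1**
Reactants: 1 methyl 3,4,5-trimethoxybenzoate
Product: 2 methyl 2-bromo-3,4,5-trimethoxybenzoate
Conditions: NBS (1.05 equiv), MeCN, 0 °C → rt
Reagents that add atoms: N-bromosuccinimide, O=C1CCC(=O)N1Br
Why: Electrophilic aromatic bromination; the two free positions are equivalent and each is ortho and para to a methoxy group, so one equivalent of reagent should give the single monobromide next to the ester.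

**Step 2**
Reactants: 2 methyl 2-bromo-3,4,5-trimethoxybenzoate; 3 methyl (E)-3-(3,4-dimethoxyphenyl)prop-2-enoate
Product: 4 methyl 2-[(E)-1-(3,4-dimethoxyphenyl)-3-methoxy-3-oxoprop-1-en-1-yl]-3,4,5-trimethoxybenzoate
Conditions: Pd(OAc)2 (5 mol %), P(t-Bu)3·HBF4 (10 mol %), Cy2NMe, 1,4-dioxane, 100 °C
Reagents that add atoms: none
Why: Mizoroki–Heck arylation; zerovalent palladium with the bulky trialkylphosphine should insert into the hindered C–Br bond and the aryl group adds to the alkene carbon remote from the ester. Syn insertion followed by syn β-hydride elimination places the new aryl group trans to the ester, so a single E isomer is expected.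

**Step 3**
Reactants: 4 methyl 2-[(E)-1-(3,4-dimethoxyphenyl)-3-methoxy-3-oxoprop-1-en-1-yl]-3,4,5-trimethoxybenzoate
Product: 5 methyl 2-[(1R)-1-(3,4-dimethoxyphenyl)-3-methoxy-3-oxopropyl]-3,4,5-trimethoxybenzoate
Conditions: [Ir(cod)(L)]B[3,5-(CF3)2C6H3]4 (2 mol %; L = 4-tert-butyl-2-[2-(diphenylphosphino)phenyl]-4,5-dihydrooxazole, enantiomer as in the remark), H2 (50 bar), CH2Cl2, rt
Reagents that add atoms: none
Why: Iridium/phosphine–oxazoline asymmetric hydrogenation of a trisubstituted acrylate, a class that includes β,β-diaryl esters. The catalyst should distinguish the flat, conjugated dimethoxyphenyl group from the twisted, doubly ortho-substituted ring A and so select one face of C1, giving the R centre; esters and arenes are not reduced.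

**Step 4**
Reactants: 5 methyl 2-[(1R)-1-(3,4-dimethoxyphenyl)-3-methoxy-3-oxopropyl]-3,4,5-trimethoxybenzoate; 6 methyl bromoacetate
Product: 8 methyl (3R)-3-(3,4-dimethoxyphenyl)-4,5,6-trimethoxy-2-(2-methoxy-2-oxoethyl)-1-oxo-2,3-dihydro-1H-indene-2-carboxylate, via indanone keto ester potassium enolate 7 (not isolated)
Conditions: KOt-Bu (1.05 equiv), THF, 0 °C; then 6, 0 °C → rt
Reagents that add atoms: none
Why: Dieckmann condensation followed by enolate C-alkylation; the only enolisable carbon of 5 closes on the ring A ester (5-exo-trig) to a keto ester held as its stabilised potassium enolate 7, which 6 should alkylate at carbon, anti to the neighbouring aryl group. The quaternary centre made here is erased in step 5, and one equivalent of base at 0 °C should leave the non-acidic diarylmethine (C1 of the target) untouched.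

**Step 5**
Reactants: 8 methyl (3R)-3-(3,4-dimethoxyphenyl)-4,5,6-trimethoxy-2-(2-methoxy-2-oxoethyl)-1-oxo-2,3-dihydro-1H-indene-2-carboxylate
Product: 9 dimethyl 2-[(R)-(3,4-dimethoxyphenyl)(2,3,4-trimethoxy-6-(methoxycarbonyl)phenyl)methyl]butanedioate (both C2 epimers)
Conditions: NaOMe (0.2 equiv), MeOH, 0 °C → rt; then AcOH
Reagents that add atoms: methanol, CO
Why: Retro-Claisen (retro-Dieckmann) cleavage; the keto ester of 8 cannot be protected as an enolate, so methoxide should add to the strained aryl ketone and expel the ester enolate, which methanol protonates to both C2 epimers of 9. Catalytic base in the cold leaves too little methoxide to drive the slower six-membered closure, and any material that does close is already 10.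

**Step 6**
Reactants: 9 dimethyl 2-[(R)-(3,4-dimethoxyphenyl)(2,3,4-trimethoxy-6-(methoxycarbonyl)phenyl)methyl]butanedioate (both C2 epimers)
Product: 10 dimethyl (1R,2S)-1-(3,4-dimethoxyphenyl)-4-hydroxy-6,7,8-trimethoxy-1,2-dihydronaphthalene-2,3-dicarboxylate (enol of the C4 ketone)
Conditions: NaOMe (3 equiv), MeOH/THF, 65 °C, Ar; then AcOH
Reagents that add atoms: none
Why: Dieckmann condensation under equilibrating alkoxide. Methoxide reversibly forms both ester enolates of 9; the C3 enolate of the CH2CO2Me arm adds to the ring A ester carbonyl C4 and methoxide is lost, forming C3–C4 and closing ring B in a 6-exo-trig mode with the enolate double bond outside the new ring. The product has a C3–H between ketone and ester and is deprotonated at once; this stabilised enolate is the only species that removes base from the equilibria and is what drives the condensation. The C2 enolate can close only to the five-membered quaternary keto ester 8, which cannot be deprotonated and reopens under the same methoxide, as step 5 shows, so the choice between C2 and C3 and between five- and six-membered ring is thermodynamic. C2 is the new element of relative configuration: its hydrogen is α to an ester and exchanges in 9 before closure and, more slowly, in the neutral keto ester that stays in equilibrium with the enolate in methanol. With C3 trigonal, allylic strain against the C3 ester pushes the C2 ester pseudoaxial, and the C8 methoxy group pushes the C1 aryl group pseudoaxial; two pseudoaxial groups on adjacent carbons are trans, so both epimers of 9 should drain to the (1R,2S) compound. C1–H is doubly benzylic but not α to a carbonyl and is not removed by methoxide, so the centre from step 3 is carried unchanged. Argon is used because the enolate of a 4-oxo-1,2-dihydronaphthalene is easily oxidised to the naphthol.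

**Step 7**
Reactants: 10 dimethyl (1R,2S)-1-(3,4-dimethoxyphenyl)-4-hydroxy-6,7,8-trimethoxy-1,2-dihydronaphthalene-2,3-dicarboxylate
Product: 11 dimethyl (1R,2S)-1-(3,4-dimethoxyphenyl)-4-hydroxy-6,7,8-trimethoxy-1,2,3,4-tetrahydronaphthalene-2,3-dicarboxylate (mixture at C3 and C4)
Conditions: NaBH4 (1.5 equiv), MeOH/THF, −10 → 0 °C
Reagents that add atoms: none
Why: Borohydride reduction of a β-keto ester through its keto tautomer; low temperature and a small excess should keep the esters intact. The new centres at C3 and C4 are removed in step 8, so their configuration is immaterial.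

**Step 8**
Reactants: 11 dimethyl (1R,2S)-1-(3,4-dimethoxyphenyl)-4-hydroxy-6,7,8-trimethoxy-1,2,3,4-tetrahydronaphthalene-2,3-dicarboxylate
Product: 13 dimethyl (1R,2S)-1-(3,4-dimethoxyphenyl)-6,7,8-trimethoxy-1,2-dihydronaphthalene-2,3-dicarboxylate, via C4 mesylate 12 (not isolated)
Conditions: MsCl, Et3N, CH2Cl2, 0 °C; then DBU, 0 °C → rt
Reagents that add atoms: none
Why: Sulfonylation and β-elimination; the benzylic C4 sulfonate, para to the C7 methoxy group and β to the C3 ester, should leave easily, and C3–H between ester and leaving group is the proton removed, giving the alkene conjugated with ring A and the ester. DBU is kept cold and brief so that C2–H is not drawn into alkene migration.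

**Step 9**
Reactants: 13 dimethyl (1R,2S)-1-(3,4-dimethoxyphenyl)-6,7,8-trimethoxy-1,2-dihydronaphthalene-2,3-dicarboxylate
Product: 14 [(1R,2S)-1-(3,4-dimethoxyphenyl)-6,7,8-trimethoxy-1,2-dihydronaphthalene-2,3-diyl]dimethanol
Conditions: i-Bu2AlH (6 equiv), CH2Cl2, −78 → 0 °C; aq. KNaC4H4O6
Reagents that add atoms: none
Why: Ester reduction with a Lewis acidic aluminium hydride, which adds 1,2 to the conjugated ester, so C3=C4 should survive. No base is present, so C1 and C2 keep their configuration.

## Compound list

1 | methyl 3,4,5-trimethoxybenzoate | COC(=O)c1cc(OC)c(OC)c(OC)c1 | starting material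
2 | methyl 2-bromo-3,4,5-trimethoxybenzoate | COC(=O)c1cc(OC)c(OC)c(OC)c1Br | intermediate
3 | methyl (E)-3-(3,4-dimethoxyphenyl)prop-2-enoate | COC(=O)/C=C/c1ccc(OC)c(OC)c1 | starting material
4 | methyl 2-[(E)-1-(3,4-dimethoxyphenyl)-3-methoxy-3-oxoprop-1-en-1-yl]-3,4,5-trimethoxybenzoate | COC(=O)/C=C(\c1ccc(OC)c(OC)c1)c1c(C(=O)OC)cc(OC)c(OC)c1OC | intermediate
5 | methyl 2-[(1R)-1-(3,4-dimethoxyphenyl)-3-methoxy-3-oxopropyl]-3,4,5-trimethoxybenzoate | COc1ccc([C@@H](CC(=O)OC)c2c(C(=O)OC)cc(OC)c(OC)c2OC)cc1OC | intermediate
6 | methyl bromoacetate | COC(=O)CBr | starting material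
7 | methyl (3R)-3-(3,4-dimethoxyphenyl)-4,5,6-trimethoxy-1-oxo-2,3-dihydro-1H-indene-2-carboxylate (in the flask as its potassium enolate; C2 labile) | COC(=O)C1C(=O)c2cc(OC)c(OC)c(OC)c2[C@H]1c1ccc(OC)c(OC)c1 | intermediate
8 | methyl (3R)-3-(3,4-dimethoxyphenyl)-4,5,6-trimethoxy-2-(2-methoxy-2-oxoethyl)-1-oxo-2,3-dihydro-1H-indene-2-carboxylate (C2 mainly with the acetate arm trans to the aryl group; either epimer serves) | COC(=O)CC1(C(=O)OC)C(=O)c2cc(OC)c(OC)c(OC)c2[C@H]1c1ccc(OC)c(OC)c1 | intermediate
9 | dimethyl 2-[(R)-(3,4-dimethoxyphenyl)(2,3,4-trimethoxy-6-(methoxycarbonyl)phenyl)methyl]butanedioate (both C2 epimers) | COc1ccc([C@@H](C(CC(=O)OC)C(=O)OC)c2c(C(=O)OC)cc(OC)c(OC)c2OC)cc1OC | intermediate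
10 | dimethyl (1R,2S)-1-(3,4-dimethoxyphenyl)-4-hydroxy-6,7,8-trimethoxy-1,2-dihydronaphthalene-2,3-dicarboxylate | COc1ccc([C@@H]2c3c(cc(OC)c(OC)c3OC)C(O)=C(C(=O)OC)[C@H]2C(=O)OC)cc1OC | intermediate
11 | dimethyl (1R,2S)-1-(3,4-dimethoxyphenyl)-4-hydroxy-6,7,8-trimethoxy-1,2,3,4-tetrahydronaphthalene-2,3-dicarboxylate (mixture at C3 and C4) | COc1ccc([C@@H]2c3c(cc(OC)c(OC)c3OC)C(O)C(C(=O)OC)[C@H]2C(=O)OC)cc1OC | intermediate
12 | dimethyl (1R,2S)-1-(3,4-dimethoxyphenyl)-4-(methanesulfonyloxy)-6,7,8-trimethoxy-1,2,3,4-tetrahydronaphthalene-2,3-dicarboxylate (mixture at C3 and C4) | COc1ccc([C@@H]2c3c(cc(OC)c(OC)c3OC)C(OS(C)(=O)=O)C(C(=O)OC)[C@H]2C(=O)OC)cc1OC | intermediate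
13 | dimethyl (1R,2S)-1-(3,4-dimethoxyphenyl)-6,7,8-trimethoxy-1,2-dihydronaphthalene-2,3-dicarboxylate | COc1ccc([C@@H]2c3c(cc(OC)c(OC)c3OC)C=C(C(=O)OC)[C@H]2C(=O)OC)cc1OC | intermediate
14 | [(1R,2S)-1-(3,4-dimethoxyphenyl)-6,7,8-trimethoxy-1,2-dihydronaphthalene-2,3-diyl]dimethanol | COc1ccc([C@@H]2c3c(cc(OC)c(OC)c3OC)C=C(CO)[C@H]2CO)cc1OC | target

## Step count and least certain steps

Total: 9 steps. Longest linear sequence: 9 steps (1 to 14); 3 and 6 enter in steps 2 and 4.

**Step 6 (key step).** Convergence at C2 may be incomplete. Once ring B is closed and the product sits as its enolate, exchange at C2 must pass through the small share of neutral keto ester. Closure may also be slow because the ring A ester is deactivated by the para C7 methoxy group, and the five-membered adduct may lose its ester group to methoxide irreversibly.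
Fallback: the stereochemical correction is moved from ring closure to the diester stage. Setting out from 10 as obtained, the accompanying dimethyl (1R,2R)-1-(3,4-dimethoxyphenyl)-4-hydroxy-6,7,8-trimethoxy-1,2-dihydronaphthalene-2,3-dicarboxylate F1 is carried through the conditions of steps 7 and 8. This passes through dimethyl (1R,2R)-1-(3,4-dimethoxyphenyl)-4-hydroxy-6,7,8-trimethoxy-1,2,3,4-tetrahydronaphthalene-2,3-dicarboxylate F2 and its C4 mesylate, dimethyl (1R,2R)-1-(3,4-dimethoxyphenyl)-4-(methanesulfonyloxy)-6,7,8-trimethoxy-1,2,3,4-tetrahydronaphthalene-2,3-dicarboxylate F3, to dimethyl (1R,2R)-1-(3,4-dimethoxyphenyl)-6,7,8-trimethoxy-1,2-dihydronaphthalene-2,3-dicarboxylate F4. In F4 the C2 hydrogen is α to an ester and allylic, so catalytic DBU in toluene at rt should exchange it, with reprotonation of the extended enolate at C2, and the trans diester should accumulate. Exposure is kept short to avoid alkene migration. The route is rejoined at 13.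

**Step 3.** Turnover may fail because the alkene carbon is screened above and below by the ortho substituents of the twisted ring A and the ortho ester may bind iridium; facial discrimination may also be poor.
Fallback: C1 is set by an electrocyclisation instead. Setting out from 1, crossed Claisen condensation with methyl acetate (NaH, THF, reflux) should give methyl 3-oxo-3-(3,4,5-trimethoxyphenyl)propanoate F5. Knoevenagel condensation with 3,4-dimethoxybenzaldehyde (piperidine, AcOH, toluene, reflux) should give methyl 3-(3,4-dimethoxyphenyl)-2-(3,4,5-trimethoxybenzoyl)prop-2-enoate F6. Nazarov cyclisation of F6 with Cu(OTf)2 and a C2-symmetric bis(oxazoline) ligand (ClCH2CH2Cl, 40 °C) closes onto one of the two equivalent ortho positions of the aryl ketone, the conrotatory sense being set by the ligand enantiomer. The route is rejoined at 7, which is alkylated with 6 (K2CO3, acetone) as in the second half of step 4; compounds 2 to 5 fall away.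

**Step 2.** Oxidative addition and alkene insertion may be slow for a doubly ortho-substituted, electron-rich aryl bromide meeting a 1,2-disubstituted alkene, with protodebromination and geometric scrambling by palladium hydride as side processes.
Fallback: the order of bond formation at C1 is changed. Setting out from 2, a Heck reaction with methyl acrylate, a monosubstituted alkene (Pd(OAc)2, P(o-tol)3, Et3N, DMF, 110 °C), should give methyl 3,4,5-trimethoxy-2-[(E)-3-methoxy-3-oxoprop-1-en-1-yl]benzoate F7. Rhodium-catalysed asymmetric 1,4-addition of 3,4-dimethoxyphenylboronic acid ([Rh(cod)Cl]2, BINAP, aq. KOH, 1,4-dioxane, 60 °C) then forms the C1–aryl bond and the stereocentre together. The route is rejoined at 5; compounds 3 and 4 and step 3 fall away.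

**Step 5.** Methoxide may attack the ester on the quaternary carbon instead of the ketone and remove it as dimethyl carbonate, because the ketone enolate is the better leaving group.
Fallback: the arm is attached while the ring A carboxyl is a carboxylate. Setting out from 5, saponification (LiOH, THF/H2O) should give 2-[(1R)-2-carboxy-1-(3,4-dimethoxyphenyl)ethyl]-3,4,5-trimethoxybenzoic acid F8. With LDA (3.3 equiv, THF, −78 → 0 °C) the aryl carboxylate is inert to the enediolate, which is alkylated by 6 at −78 °C to 2-[(1R)-2-carboxy-1-(3,4-dimethoxyphenyl)-4-methoxy-4-oxobutyl]-3,4,5-trimethoxybenzoic acid F9 (both C2 epimers). Esterification (MeOH, H2SO4, reflux) gives the triester. The route is rejoined at 9; compounds 7 and 8 fall away.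

**Step 8.** Under DBU the alkene may migrate from C3=C4 into C2=C3 or C1=C2 through the C2 enolate, which would also put C1 at risk; chloride may substitute at C4.
Fallback: the oxygen is removed without an elimination. Setting out from 10, the enol is converted into dimethyl (1R,2S)-1-(3,4-dimethoxyphenyl)-6,7,8-trimethoxy-4-(trifluoromethanesulfonyloxy)-1,2-dihydronaphthalene-2,3-dicarboxylate F10 (Tf2O, i-Pr2NEt, CH2Cl2, −78 °C). Its C4–O bond is replaced by C4–H with Pd(OAc)2, PPh3, HCO2H and Et3N in DMF at 60 °C. The route is rejoined at 13; steps 7 and 8 fall away.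

## Further compounds

F1 | step 6 | dimethyl (1R,2R)-1-(3,4-dimethoxyphenyl)-4-hydroxy-6,7,8-trimethoxy-1,2-dihydronaphthalene-2,3-dicarboxylate | COc1ccc([C@@H]2c3c(cc(OC)c(OC)c3OC)C(O)=C(C(=O)OC)[C@@H]2C(=O)OC)cc1OC
F2 | step 6 | dimethyl (1R,2R)-1-(3,4-dimethoxyphenyl)-4-hydroxy-6,7,8-trimethoxy-1,2,3,4-tetrahydronaphthalene-2,3-dicarboxylate (mixture at C3 and C4) | COc1ccc([C@@H]2c3c(cc(OC)c(OC)c3OC)C(O)C(C(=O)OC)[C@@H]2C(=O)OC)cc1OC
F3 | step 6 | dimethyl (1R,2R)-1-(3,4-dimethoxyphenyl)-4-(methanesulfonyloxy)-6,7,8-trimethoxy-1,2,3,4-tetrahydronaphthalene-2,3-dicarboxylate (mixture at C3 and C4) | COc1ccc([C@@H]2c3c(cc(OC)c(OC)c3OC)C(OS(C)(=O)=O)C(C(=O)OC)[C@@H]2C(=O)OC)cc1OC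
F4 | step 6 | dimethyl (1R,2R)-1-(3,4-dimethoxyphenyl)-6,7,8-trimethoxy-1,2-dihydronaphthalene-2,3-dicarboxylate | COc1ccc([C@@H]2c3c(cc(OC)c(OC)c3OC)C=C(C(=O)OC)[C@@H]2C(=O)OC)cc1OC
F5 | step 3 | methyl 3-oxo-3-(3,4,5-trimethoxyphenyl)propanoate | COC(=O)CC(=O)c1cc(OC)c(OC)c(OC)c1
F6 | step 3 | methyl 3-(3,4-dimethoxyphenyl)-2-(3,4,5-trimethoxybenzoyl)prop-2-enoate (alkene geometry not fixed) | COC(=O)C(=Cc1ccc(OC)c(OC)c1)C(=O)c1cc(OC)c(OC)c(OC)c1
F7 | step 2 | methyl 3,4,5-trimethoxy-2-[(E)-3-methoxy-3-oxoprop-1-en-1-yl]benzoate | COC(=O)/C=C/c1c(C(=O)OC)cc(OC)c(OC)c1OC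
F8 | step 5 | 2-[(1R)-2-carboxy-1-(3,4-dimethoxyphenyl)ethyl]-3,4,5-trimethoxybenzoic acid | COc1ccc([C@@H](CC(=O)O)c2c(C(=O)O)cc(OC)c(OC)c2OC)cc1OC
F9 | step 5 | 2-[(1R)-2-carboxy-1-(3,4-dimethoxyphenyl)-4-methoxy-4-oxobutyl]-3,4,5-trimethoxybenzoic acid (both C2 epimers) | COc1ccc([C@@H](C(CC(=O)OC)C(=O)O)c2c(C(=O)O)cc(OC)c(OC)c2OC)cc1OC
F10 | step 8 | dimethyl (1R,2S)-1-(3,4-dimethoxyphenyl)-6,7,8-trimethoxy-4-(trifluoromethanesulfonyloxy)-1,2-dihydronaphthalene-2,3-dicarboxylate | COc1ccc([C@@H]2c3c(cc(OC)c(OC)c3OC)C(OS(=O)(=O)C(F)(F)F)=C(C(=O)OC)[C@H]2C(=O)OC)cc1OC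
A1 | alternative 1 | (E)-3-(3,4-dimethoxyphenyl)prop-2-en-1-yl 3-(3,4,5-trimethoxyphenyl)prop-2-ynoate | COc1ccc(/C=C/COC(=O)C#Cc2cc(OC)c(OC)c(OC)c2)cc1OC
A2 | alternative 1 | 1,2-trans 1-(3,4-dimethoxyphenyl)-6,7,8-trimethoxy-1,2-dihydronaphthalene 3,2-carbolactone (C9 carbonyl, C9' CH2O) | COc1ccc([C@@H]2c3c(cc(OC)c(OC)c3OC)C=C3C(=O)OC[C@@H]23)cc1OC
A3 | alternative 2 | trans-2-[(tert-butyldimethylsilyloxy)methyl]-3-(3,4-dimethoxyphenyl)-4,5,6-trimethoxyindan-1-one | COc1ccc([C@@H]2c3c(cc(OC)c(OC)c3OC)C(=O)[C@H]2CO[Si](C)(C)C(C)(C)C)cc1OC
A4 | alternative 2 | trimethylsilyldiazomethane | C[Si](C)(C)C=[N+]=[N-]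
A5 | alternative 2 | trans-1-(3,4-dimethoxyphenyl)-6,7,8-trimethoxy-2-[(tert-butyldimethylsilyloxy)methyl]tetralin-3-one (target numbering) | COc1ccc([C@@H]2c3c(cc(OC)c(OC)c3OC)CC(=O)[C@H]2CO[Si](C)(C)C(C)(C)C)cc1OC
A6 | alternative 3 | 2-[(3,4-dimethoxyphenyl)methyl]-3,4,5-trimethoxybenzaldehyde | COc1ccc(Cc2c(C=O)cc(OC)c(OC)c2OC)cc1OC
A7 | alternative 3 | dimethyl fumarate | COC(=O)/C=C/C(=O)OC
A8 | alternative 3 | dimethyl 1-(3,4-dimethoxyphenyl)-4-hydroxy-6,7,8-trimethoxy-1,2,3,4-tetrahydronaphthalene-2,3-dicarboxylate (1,2-trans, 2,3-trans, 3,4-cis) | COc1ccc([C@@H]2c3c(cc(OC)c(OC)c3OC)[C@H](O)[C@H](C(=O)OC)[C@H]2C(=O)OC)cc1OC
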